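**Retrosynthetic overview**

1. Target 19 is cut between the benzylic carbon C1″ and the stereocentre C2″ of the C8 side chain, giving flavone-8-carbaldehyde 10 (7-, 2′- and 4′-OH as tert-butyl carbonates) and the (E)-γ-alkyl-β-methylallyl boronate 15.
2. Enabling feature: on ring A the phenolic oxygen on C7 is ortho to C8, so O7–C7–C8–C1″ can pass through an o-quinone methide (O=C7, C8=C1″). An oxygen on C1″ can therefore organise the C1″–C2″ bond formation and then be excised by hydride, and the isopropenyl group on C2″ (C3″=CH2) is the imprint of γ-selective allyl transfer.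
3. Key step: 10, 15 and borohydride are joined in one flask (asymmetric allylboration, O→O Boc shift, o-quinone methide reduction, methanolysis of the remaining carbonates and the silyl ether) to give 19 directly.
4. Rings A and B are bought as arenes; ring C (the pyranone) is the only ring that is built (Claisen–Schmidt condensation of 2 and 4, then iodine-mediated oxidative cyclisation), followed by C8 formylation and a protecting-group exchange (7 → 8 → 9 → 10).
5. Boronate 15 comes from 2-methylhex-5-en-2-ol by silylation, cross-metathesis with isopropenyl-Bpin and Matteson homologation, which fix the alkene geometry.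

Key step: step 12

Remark: compounds 1, 11 and 13 are assumed to be catalogue chemicals; side-chain atoms are numbered C1″ (benzylic CH2) to C6″.

**Route**

Step 1
Reactants: 1 1-(2,4-dihydroxy-6-methoxyphenyl)ethan-1-one
Product: 2 1-[4-(benzyloxy)-2-hydroxy-6-methoxyphenyl]ethan-1-one
Conditions: BnBr (1.05 equiv), K2CO3, acetone, reflux
Reagents that add atoms: benzyl bromide, BrCc1ccccc1
Why: Williamson etherification; the 2-OH is tied up in a hydrogen bond to the acetyl carbonyl, so only the 4-OH should be alkylated.

Step 2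
Reactants: 3 2,4-dihydroxybenzaldehyde
Product: 4 2,4-bis(methoxymethoxy)benzaldehyde
Conditions: MOMCl (3 equiv), i-Pr2NEt, CH2Cl2, 0 °C → reflux
Reagents that add atoms: chloromethyl methyl ether, COCCl
Why: O-alkylation with an α-chloro ether (acetal formation) should protect both phenols, the chelated 2-OH needing the excess reagent and warming.

Step 3
Reactants: 2 1-[4-(benzyloxy)-2-hydroxy-6-methoxyphenyl]ethan-1-one; 4 2,4-bis(methoxymethoxy)benzaldehyde
Product: 5 (E)-1-[4-(benzyloxy)-2-hydroxy-6-methoxyphenyl]-3-[2,4-bis(methoxymethoxy)phenyl]prop-2-en-1-one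
Conditions: KOH, EtOH/H2O, rt
Reagents that add atoms: none
Why: Claisen–Schmidt condensation; the ketone enolate adds to the non-enolisable aldehyde and E1cB dehydration should give the E-enone, benzyl and MOM ethers being stable to base.

Step 4
Reactants: 5 (E)-1-[4-(benzyloxy)-2-hydroxy-6-methoxyphenyl]-3-[2,4-bis(methoxymethoxy)phenyl]prop-2-en-1-one
Product: 6 7-(benzyloxy)-2-[2,4-bis(methoxymethoxy)phenyl]-5-methoxy-4H-chromen-4-one
Conditions: I2 (10 mol%), DMSO, 120 °C
Reagents that add atoms: none
Why: Iodine-catalysed oxidative cyclisation of a 2′-hydroxychalcone (6-endo oxa-Michael addition, α-iodination, loss of HI, DMSO as terminal oxidant) should close the pyranone ring; the non-chelated aryl MOM ethers and the benzyl ether are expected to tolerate catalytic iodine.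

Step 5
Reactants: 6 7-(benzyloxy)-2-[2,4-bis(methoxymethoxy)phenyl]-5-methoxy-4H-chromen-4-one
Product: 7 2-[2,4-bis(methoxymethoxy)phenyl]-7-hydroxy-5-methoxy-4H-chromen-4-one
Conditions: H2 (1 atm), Pd/C, EtOAc/MeOH, rt
Reagents that add atoms: none
Why: Hydrogenolysis of the benzyl aryl ether; the MOM acetals and the electron-poor C2=C3 bond of the flavone should be inert at 1 atm and rt.

Step 6
Reactants: 7 2-[2,4-bis(methoxymethoxy)phenyl]-7-hydroxy-5-methoxy-4H-chromen-4-one
Product: 8 2-[2,4-bis(methoxymethoxy)phenyl]-7-hydroxy-5-methoxy-4-oxo-4H-chromene-8-carbaldehyde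
Conditions: MgCl2, Et3N, (CH2O)n, MeCN, reflux; dilute citric acid work-up
Reagents that add atoms: paraformaldehyde (as formaldehyde), C=O
Why: Magnesium-mediated ortho-formylation (Casnati–Skattebøl): the Mg phenoxide delivers formaldehyde to an ortho carbon and a second formaldehyde oxidises the benzylic alkoxide; C8 (between O7 and the ring oxygen O1) should be preferred over C6 (flanked by the 5-OMe group) as in other electrophilic substitutions of 5-alkoxy-7-hydroxychromones, and the basic medium preserves the MOM groups.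

Step 7
Reactants: 8 2-[2,4-bis(methoxymethoxy)phenyl]-7-hydroxy-5-methoxy-4-oxo-4H-chromene-8-carbaldehyde
Product: 9 2-(2,4-dihydroxyphenyl)-7-hydroxy-5-methoxy-4-oxo-4H-chromene-8-carbaldehyde
Conditions: 3 M HCl, MeOH, 50 °C
Reagents that add atoms: none
Why: Acid-catalysed acetal methanolysis should remove both MOM groups while no acid-sensitive group is yet present, so that all three phenols can carry the same base-labile group in the key step.

Step 8
Reactants: 9 2-(2,4-dihydroxyphenyl)-7-hydroxy-5-methoxy-4-oxo-4H-chromene-8-carbaldehyde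
Product: 10 2-{2,4-bis[(tert-butoxycarbonyl)oxy]phenyl}-8-formyl-5-methoxy-4-oxo-4H-chromen-7-yl tert-butyl carbonate
Conditions: Boc2O (3.5 equiv), DMAP (cat.), i-Pr2NEt, THF, 0 °C → rt
Reagents that add atoms: di-tert-butyl dicarbonate, CC(C)(C)OC(=O)OC(=O)OC(C)(C)C
Why: DMAP-catalysed O-acylation should give the tris(carbonate); the 7-O-Boc group next to the aldehyde is the latent trigger for the o-quinone methide, and the two B-ring carbonates fall by mild methanolysis.

Step 9
Reactants: 11 2-methylhex-5-en-2-ol
Product: 12 trimethyl[(2-methylhex-5-en-2-yl)oxy]silane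
Conditions: TMSCl, imidazole, CH2Cl2, 0 °C → rt
Reagents that add atoms: chlorotrimethylsilane, C[Si](C)(C)Cl
Why: Silylation of the tertiary alcohol removes the acidic OH before step 11 and blocks 6-exo oxa-Michael capture of the quinone methide in step 12, yet the TMS ether is cleaved in the final basic methanolysis.

Step 10
Reactants: 12 trimethyl[(2-methylhex-5-en-2-yl)oxy]silane; 13 4,4,5,5-tetramethyl-2-(prop-1-en-2-yl)-1,3,2-dioxaborolane
Product: 14 trimethyl{[(5Z)-2-methyl-6-(4,4,5,5-tetramethyl-1,3,2-dioxaborolan-2-yl)hept-5-en-2-yl]oxy}silane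
Conditions: (H2IMes)(PCy3)Cl2Ru=CHPh (5 mol%), 13 (3 equiv), CH2Cl2, 40 °C
Reagents that add atoms: none
Why: Ruthenium-catalysed olefin cross-metathesis of a terminal alkene with a 1,1-disubstituted vinylboronate; the metallacycle should place the alkyl chain trans to the bulky boryl group, which fixes the trisubstituted alkene geometry (Z by CIP because CH3 outranks B).

Step 11
Reactants: 14 trimethyl{[(5Z)-2-methyl-6-(4,4,5,5-tetramethyl-1,3,2-dioxaborolan-2-yl)hept-5-en-2-yl]oxy}silane
Product: 15 trimethyl{[(5E)-2,6-dimethyl-7-(4,4,5,5-tetramethyl-1,3,2-dioxaborolan-2-yl)hept-5-en-2-yl]oxy}silane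
Conditions: BrCH2Cl, n-BuLi, THF, −78 °C → rt
Reagents that add atoms: bromochloromethane, ClCBr
Why: Matteson homologation: chloromethyllithium forms the boron ate complex and 1,2-migration of the alkenyl group with loss of chloride inserts CH2 into the C–B bond with retention of the alkene geometry (chain trans to CH2B, now E by CIP).

Step 12
Reactants: 10 2-{2,4-bis[(tert-butoxycarbonyl)oxy]phenyl}-8-formyl-5-methoxy-4-oxo-4H-chromen-7-yl tert-butyl carbonate; 15 trimethyl{[(5E)-2,6-dimethyl-7-(4,4,5,5-tetramethyl-1,3,2-dioxaborolan-2-yl)hept-5-en-2-yl]oxy}silane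
Product: 19 2-(2,4-dihydroxyphenyl)-7-hydroxy-8-[(2R)-5-hydroxy-5-methyl-2-(prop-1-en-2-yl)hexyl]-5-methoxy-4H-chromen-4-one, via boronate ester 16 (not isolated), via o-quinone methide 17 (not isolated), via bis-carbonate silyl ether 18 (not isolated)
Conditions: (S)-TRIP (5 mol%), 4 Å MS, toluene, −30 → 0 °C; then NaBH4 (5 equiv), THF/MeOH, −20 °C → rt; then K2CO3 (cat.), MeOH, rt; citric acid work-up
Reagents that add atoms: none
Why: The chiral phosphoric acid hydrogen-bonds a boronate oxygen of 15 and the formyl C–H of 10, and the γ-carbon of 15 adds to C=O through a closed six-membered chair (Zimmerman–Traxler) transition state, forming the C1″–C2″ bond with allyl transposition, which creates the isopropenyl group and gives borate 16. Borohydride/methoxide then turns 16 into a benzylic alkoxide that takes the neighbouring 7-O-Boc group by a six-membered O→O acyl shift; the freed phenoxide expels tert-butyl carbonate to give o-quinone methide 17, hydride adds at C1″ and rearomatises ring A to 18, and methanolysis removes the two B-ring carbonates and the silyl ether. The closest known reaction types are the BINOL-phosphoric-acid-catalysed allyl- and crotylboration of aryl aldehydes with pinacol boronates and the anionic generation and borohydride reduction of o-quinone methides from o-OBoc benzylic alkoxides. No ring of the target is closed; the only cyclic arrays are the chair transition state and the transient exocyclic quinone methide. C2″ is controlled by the catalyst ((S)-TRIP, addition to the Si face of the aldehyde, as expected from the model in which (R)-TRIP gives Re-face addition) together with the E geometry of 15 (chain equatorial, anti adduct, 1S,2S in 16); the carbinol centre is then erased and C2″ remains as R in 17–19. The step needs γ- over α-allyl transfer (secured by the closed boron transition state), hydride capture of 17 faster than capture by oxygen nucleophiles or tautomerisation to a styrene (large excess of borohydride, tertiary OH masked as TMS ether) and survival of the pyranone carbonyl (a vinylogous ester, deactivated further once the 7-phenoxide forms).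

**Compound list**

1 | 1-(2,4-dihydroxy-6-methoxyphenyl)ethan-1-one | CC(=O)c1c(O)cc(O)cc1OC | starting material
2 | 1-[4-(benzyloxy)-2-hydroxy-6-methoxyphenyl]ethan-1-one | CC(=O)c1c(O)cc(OCc2ccccc2)cc1OC | intermediate
3 | 2,4-dihydroxybenzaldehyde | O=Cc1ccc(O)cc1O | starting material
4 | 2,4-bis(methoxymethoxy)benzaldehyde | COCOc1ccc(C=O)c(OCOC)c1 | intermediate
5 | (E)-1-[4-(benzyloxy)-2-hydroxy-6-methoxyphenyl]-3-[2,4-bis(methoxymethoxy)phenyl]prop-2-en-1-one | COCOc1ccc(/C=C/C(=O)c2c(O)cc(OCc3ccccc3)cc2OC)c(OCOC)c1 | intermediate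
6 | 7-(benzyloxy)-2-[2,4-bis(methoxymethoxy)phenyl]-5-methoxy-4H-chromen-4-one | COCOc1ccc(-c2cc(=O)c3c(OC)cc(OCc4ccccc4)cc3o2)c(OCOC)c1 | intermediate
7 | 2-[2,4-bis(methoxymethoxy)phenyl]-7-hydroxy-5-methoxy-4H-chromen-4-one | COCOc1ccc(-c2cc(=O)c3c(OC)cc(O)cc3o2)c(OCOC)c1 | intermediate
8 | 2-[2,4-bis(methoxymethoxy)phenyl]-7-hydroxy-5-methoxy-4-oxo-4H-chromene-8-carbaldehyde | COCOc1ccc(-c2cc(=O)c3c(OC)cc(O)c(C=O)c3o2)c(OCOC)c1 | intermediate
9 | 2-(2,4-dihydroxyphenyl)-7-hydroxy-5-methoxy-4-oxo-4H-chromene-8-carbaldehyde | COc1cc(O)c(C=O)c2oc(-c3ccc(O)cc3O)cc(=O)c12 | intermediate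
10 | 2-{2,4-bis[(tert-butoxycarbonyl)oxy]phenyl}-8-formyl-5-methoxy-4-oxo-4H-chromen-7-yl tert-butyl carbonate | COc1cc(OC(=O)OC(C)(C)C)c(C=O)c2oc(-c3ccc(OC(=O)OC(C)(C)C)cc3OC(=O)OC(C)(C)C)cc(=O)c12 | intermediate
11 | 2-methylhex-5-en-2-ol | C=CCCC(C)(C)O | starting material
12 | trimethyl[(2-methylhex-5-en-2-yl)oxy]silane | C=CCCC(C)(C)O[Si](C)(C)C | intermediate
13 | 4,4,5,5-tetramethyl-2-(prop-1-en-2-yl)-1,3,2-dioxaborolane (isopropenyl-Bpin) | C=C(C)B1OC(C)(C)C(C)(C)O1 | starting material
14 | trimethyl{[(5Z)-2-methyl-6-(4,4,5,5-tetramethyl-1,3,2-dioxaborolan-2-yl)hept-5-en-2-yl]oxy}silane | C[Si](C)(C)OC(C)(C)CC/C=C(\C)B1OC(C)(C)C(C)(C)O1 | intermediate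
15 | trimethyl{[(5E)-2,6-dimethyl-7-(4,4,5,5-tetramethyl-1,3,2-dioxaborolan-2-yl)hept-5-en-2-yl]oxy}silane | C[Si](C)(C)OC(C)(C)CC/C=C(\C)CB1OC(C)(C)C(C)(C)O1 | intermediate
16 | boronate ester (not isolated): O-Bpin derivative of the (1S,2S)-anti carbinol formed at C8 from 10 and 15; 7-, 2′-, 4′-O-Boc and side-chain O-TMS retained | C=C(C)[C@H](CCC(C)(C)O[Si](C)(C)C)[C@H](OB1OC(C)(C)C(C)(C)O1)c1c(OC(=O)OC(C)(C)C)cc(OC)c2c(=O)cc(-c3ccc(OC(=O)OC(C)(C)C)cc3OC(=O)OC(C)(C)C)oc12 | intermediate
17 | o-quinone methide (not isolated): ring A as 7-oxo-8-alkylidene dienone (O=C7, C8=C1″), (2R) side chain with O-TMS, 2′- and 4′-O-Boc | C=C(C)[C@H](CCC(C)(C)O[Si](C)(C)C)C=C1C(=O)C=C(OC)C2=C1OC(=CC2=O)c1ccc(OC(=O)OC(C)(C)C)cc1OC(=O)OC(C)(C)C | intermediate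
18 | bis-carbonate silyl ether (not isolated): 2′,4′-bis-O-Boc, side-chain O-TMS derivative of 19 with free 7-OH | C=C(C)[C@H](CCC(C)(C)O[Si](C)(C)C)Cc1c(O)cc(OC)c2c(=O)cc(-c3ccc(OC(=O)OC(C)(C)C)cc3OC(=O)OC(C)(C)C)oc12 | intermediate
19 | 2-(2,4-dihydroxyphenyl)-7-hydroxy-8-[(2R)-5-hydroxy-5-methyl-2-(prop-1-en-2-yl)hexyl]-5-methoxy-4H-chromen-4-one | C=C(C)[C@H](CCC(C)(C)O)Cc1c(O)cc(OC)c2c(=O)cc(-c3ccc(O)cc3O)oc12 | target

**Step count and risks**

Total step count: 12. Longest linear sequence: 8 steps (1 → 3 → 4 → 5 → 6 → 7 → 8 → 12, or the equally long line beginning with step 2).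

Steps most likely to fail:

1. Step 12. What may go wrong: insufficient facial discrimination of the doubly ortho-substituted aldehyde by the phosphoric acid, or loss of the 7-carbonate by intermolecular methanolysis before the O→O shift. In the one-flask version neither can be corrected, because the carbinol centre that reports on selectivity is erased at once. The fallback sets out from 10 (with 15) and interrupts the sequence after the allylboration (with the acid, or thermally without it, which gives the same anti adduct through the same chair). Aqueous triethanolamine work-up should release the (1S,2S)-carbinol F1, which is isolable because the Boc shift needs the alkoxide. At this stage the syn diastereomer (from any Z isomer of 15) is removed by chromatography and the minor enantiomer by preparative HPLC on a chiral stationary phase, so enantiopurity is secured by resolution instead of catalysis. Pure F1 is then treated on its own with NaBH4 in THF/MeOH (alkoxide formation, Boc shift, quinone methide 17, hydride addition), which comes back to the route at 18; catalytic K2CO3 in MeOH converts 18 into 19 as before.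

2. Step 6. What may go wrong: attack at C6 instead of C8, or stalling of the formylation on the weakly nucleophilic vinylogous-acid phenoxide. The fallback sets out from 7. O-Allylation (allyl bromide, K2CO3, acetone) should give the 7-allyl ether F2. Aromatic Claisen rearrangement (N,N-diethylaniline, 190 °C), for which migration to C8 is the rule in 5-alkoxy-7-allyloxychromones, should give the 8-allyl phenol F3. Double-bond migration (RuHCl(CO)(PPh3)3 cat., toluene, 80 °C) should give the 8-(E)-propenyl phenol F4, and Lemieux–Johnson cleavage (OsO4 cat., NaIO4, 2,6-lutidine, dioxane/H2O) should deliver aldehyde 8, where the route is rejoined.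

3. Step 10. What may go wrong: sluggish cross-metathesis of the 1,1-disubstituted vinylboronate in competition with homodimerisation of 12, or incomplete control of the trisubstituted alkene geometry, which would turn into loss of enantiopurity in step 12. The fallback sets out from 11. Cross-metathesis with 2-methylbut-2-ene (same Ru catalyst, neat) should give 2,6-dimethylhept-5-en-2-ol F5. SeO2 (cat.)/t-BuOOH should oxidise the E-methyl group selectively (ene reaction, then [2,3]-shift) to the (E)-allylic alcohol F6. Pd-catalysed borylation of the allylic alcohol ([Pd(MeCN)4](BF4)2 cat., B2pin2, DMSO/MeOH) should give the (E)-allylboronate F7 with boron at the primary terminus, and silylation (TMSCl, imidazole) comes back to the route at 15.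

Further compounds
F1 | step 12 | tert-butyl 2-{2,4-bis[(tert-butoxycarbonyl)oxy]phenyl}-8-[(1S,2S)-1-hydroxy-5-methyl-2-(prop-1-en-2-yl)-5-[(trimethylsilyl)oxy]hexyl]-5-methoxy-4-oxo-4H-chromen-7-yl carbonate | C=C(C)[C@H](CCC(C)(C)O[Si](C)(C)C)[C@H](O)c1c(OC(=O)OC(C)(C)C)cc(OC)c2c(=O)cc(-c3ccc(OC(=O)OC(C)(C)C)cc3OC(=O)OC(C)(C)C)oc12
F2 | step 6 | 7-(allyloxy)-2-[2,4-bis(methoxymethoxy)phenyl]-5-methoxy-4H-chromen-4-one | C=CCOc1cc(OC)c2c(=O)cc(-c3ccc(OCOC)cc3OCOC)oc2c1
F3 | step 6 | 8-allyl-2-[2,4-bis(methoxymethoxy)phenyl]-7-hydroxy-5-methoxy-4H-chromen-4-one | C=CCc1c(O)cc(OC)c2c(=O)cc(-c3ccc(OCOC)cc3OCOC)oc12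
F4 | step 6 | 2-[2,4-bis(methoxymethoxy)phenyl]-7-hydroxy-5-methoxy-8-[(E)-prop-1-en-1-yl]-4H-chromen-4-one | C/C=C/c1c(O)cc(OC)c2c(=O)cc(-c3ccc(OCOC)cc3OCOC)oc12
F5 | step 10 | 2,6-dimethylhept-5-en-2-ol | CC(C)=CCCC(C)(C)O
F6 | step 10 | (2E)-2,6-dimethylhept-2-ene-1,6-diol | OC/C(C)=C/CCC(C)(C)O
F7 | step 10 | (5E)-2,6-dimethyl-7-(4,4,5,5-tetramethyl-1,3,2-dioxaborolan-2-yl)hept-5-en-2-ol | CC(C)(O)CC/C=C(\C)CB1OC(C)(C)C(C)(C)O1
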